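## Retrosynthetic overview

- Ampelopsin B ⇒ open-chain hexaphenol with only the C7 stereocentre, by cutting C8'–C(ring A) and C7'–O. Forward, one oxidative dearomatisation of the 4-hydroxystyryl phenol gives a quinone-methide cation that the symmetric resorcinol ring A traps through C (seven-membered ring) and then O (dihydrofuran).
- Hexaphenol ⇒ two resveratrol units, by cutting C7–C(ring B). Forward, a chiral acid tautomerises a 4-hydroxystilbene to its p-quinone methide and a resorcinol adds to it enantioselectively (Friedel–Crafts).
- Complementary masking decides which unit plays which role: 3,5-di-O-acetylresveratrol (only 4'-OH free) can only be the electrophile, and 4'-O-acetylresveratrol (only the resorcinol free) can only be the nucleophile.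
- Ring order: acyclic C7 centre → seven-membered carbocycle → dihydrobenzofuran, the last two in the same operation.

Labels: C7/C8 = CH(Ar)–CH2 bridge of the seven-membered ring; C8'/C7' = CH and O–CH(Ar) of the dihydrofuran; ring A = resorcinol ring fused to the furan; ring B = resorcinol ring on C8'. The target is (7S,7'S,8'S).

Assumption: resveratrol triacetate (3) is bought as a catalogue compound; if not, Ac2O/pyridine on 1 adds one step.

The sense of induction in step 3 is not assigned in advance; the first run shows which enantiomer of the acid gives (S)-5.

## Route

Step 1
Reactants: 1, resveratrol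
Product: 2, 4'-O-acetylresveratrol (acetate on the para-phenol only; resorcinol OHs free)
Conditions: vinyl acetate (5 equiv), Novozym 435 (CAL-B), t-amyl alcohol, 40 °C
Reagents that add atoms: vinyl acetate, C=COC(C)=O
Why: Lipase-catalysed regioselective transesterification; CAL-B acylates only the unhindered 4'-OH, and no stereocentre is involved.

Step 2
Reactants: 3, resveratrol triacetate
Product: 4, 3,5-di-O-acetylresveratrol (4'-OH free; both resorcinol OHs acetylated)
Conditions: n-BuOH (4 equiv), Novozym 435, MTBE, 40 °C
Reagents that add atoms: none
Why: Regioselective enzymatic alcoholysis; the same enzyme removes the 4'-acetate first and leaves the two hindered resorcinol acetates.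

Step 3
Reactants: 2 (2 equiv) and 4 (1 equiv, added by syringe pump)
Product: 5, (S)-1-(4-hydroxyphenyl)-1-{2,4-dihydroxy-6-[(E)-4-acetoxystyryl]phenyl}-2-(3,5-diacetoxyphenyl)ethane (new C7–C bond to C2 of the resorcinol ring of 2)
Conditions: TRIP N-triflylphosphoramide (5 mol %, whichever enantiomer leads to the 7S series), CH2Cl2–PhCF3, 0 °C → rt
Reagents that add atoms: none
Why: Proposed new method: the chiral acid protonates C8 of 4 to give the dearomatised p-quinone methide of its 4-hydroxyphenyl ring within a chiral ion pair, and the H-bonded resorcinol of 2 adds 1,6 through its ortho/para-activated C2 to set C7 (S), with the acetates ensuring 4 is the only electrophile and 2 the only good nucleophile; the closest known reaction types are chiral-phosphoric-acid-catalysed 1,6-Friedel–Crafts additions of phenols to p-quinone methides and chiral-acid hydrofunctionalisation of hydroxystyrenes via quinone methides.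

Step 4
Reactants: 5
Product: 6, (S)-1-(4-hydroxyphenyl)-1-{2,4-dihydroxy-6-[(E)-4-hydroxystyryl]phenyl}-2-(3,5-dihydroxyphenyl)ethane (hexaphenol)
Conditions: K2CO3 (4 equiv), degassed MeOH, 0 °C, Ar; then AcOH
Reagents that add atoms: none
Why: Mild methanolysis of three aryl acetates; the C7–H is not acidic and there is no retro-Friedel–Crafts pathway under base, so C7 is untouched.

Step 5
Reactants: 6
Product: 7, ampelopsin B, (7S,7'S,8'S)
Conditions: FeCl3·6H2O (2.2 equiv, slow addition), acetone, 1 mM, 0 °C → rt, Ar
Reagents that add atoms: none
Why: Proposed new method: two-electron oxidation of the only 4-hydroxystilbene phenol dearomatises it to a quinone-methide cation electrophilic at C8'; ring A attacks through either of its two equivalent ortho carbons (Friedel–Crafts, seven-membered ring), C8' being set by C7 through a compact transition state with the quinone-methide arm over the reacting C=C–OH edge and anti to the C7 aryl, and the adjacent OH then adds 1,6 to the resulting p-quinone methide to give the trans-dihydrobenzofuran (C7', thermodynamic); the closest known reaction is the Fe(III)/Tl(III) oxidative phenol–stilbene (3+2) coupling that converts resveratrol into ε-viniferin, here run intramolecularly.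

## Compound list

1 | resveratrol, (E)-3,5,4'-trihydroxystilbene | Oc1ccc(/C=C/c2cc(O)cc(O)c2)cc1 | starting material
2 | 4'-O-acetylresveratrol | CC(=O)Oc1ccc(/C=C/c2cc(O)cc(O)c2)cc1 | intermediate
3 | resveratrol triacetate | CC(=O)Oc1ccc(/C=C/c2cc(OC(C)=O)cc(OC(C)=O)c2)cc1 | starting material
4 | 3,5-di-O-acetylresveratrol | CC(=O)Oc1cc(/C=C/c2ccc(O)cc2)cc(OC(C)=O)c1 | intermediate
5 | (S)-triacetate Friedel–Crafts adduct | Oc1ccc([C@@H](c2c(O)cc(O)cc2/C=C/c2ccc(OC(C)=O)cc2)Cc2cc(OC(C)=O)cc(OC(C)=O)c2)cc1 | intermediate
6 | (S)-hexaphenol | Oc1ccc([C@@H](c2c(O)cc(O)cc2/C=C/c2ccc(O)cc2)Cc2cc(O)cc(O)c2)cc1 | intermediate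
7 | ampelopsin B, (7S,7'S,8'S) | Oc1ccc([C@@H]2Cc3cc(O)cc4c3[C@H](c3cc(O)cc(O)c32)[C@@H](c2ccc(O)cc2)O4)cc1 | target

## Summary

Total steps: 5. Longest linear sequence: 4 (1 → 2 → 5 → 6 → 7, or 3 → 4 → 5 → 6 → 7).

Steps most likely to fail:

1. Step 5. Risks are intermolecular radical coupling or over-oxidation, and formation of the C8' epimer if the quinone-methide arm reacts from the open (exo) orientation; the stereochemical preference is argued, not proven. Fallback: a redox-neutral end-game. Use the alkyne analogue of 2, 4-[(3,5-dihydroxyphenyl)ethynyl]phenyl acetate, in step 3; then Au(I)-catalysed 7-exo-dig hydroarylation by ring A, followed by acid-mediated protonation at C8' and O-closure through the p-quinone methide. This needs no oxidant and puts C8'/C7' under thermodynamic control.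

2. Step 3. Risks are slow quinone-methide formation from a stilbene, C2 versus C4 attack on the resorcinol, and modest ee. Fallback: set C7 by reduction instead of C–C bond formation. Build the C7=C8 triarylethylene (Friedel–Crafts acylation of the ring B resorcinol with 4-hydroxybenzoic acid, benzyl-metal addition, dehydration), then reduce its p-quinone methide with a chiral phosphoric acid and Hantzsch ester, a known reaction for 1,1-diaryl alkenes.

3. Step 2. Risk is over-deacetylation or wrong-site deacetylation, which would unmask the ring that must stay non-nucleophilic. Fallback: build 4 by C–C coupling. Heck reaction of 5-iodo-1,3-phenylene diacetate with 4-(tert-butyldimethylsilyloxy)styrene, then buffered fluoride (TBAF/AcOH).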